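**Assumption:** the target SMILES has no stereodescriptor and no stereocentre, and the biaryl axis has only two ortho substituents (freely rotating), so the target is one achiral compound and no stereocontrol is needed.

## Retrosynthetic overview

- Target ⇒ two-fold O-demethylation of the 7,8'-dimethoxy bichromone.
- Both 4-pyranone rings ⇒ closed last and together, by acid cyclodehydration of an open bis(β-diketone).
- Bis(β-diketone) ⇒ two-fold intermolecular Claisen condensation of a biaryl bis(2-hydroxyacetophenone) with ethyl 3-phenylpropanoate. This key step forms both CH2–C(=O) bonds and brings in both phenylethyl arms.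
- Biaryl bis(acetophenone) ⇒ Suzuki–Miyaura coupling of an aryl boronate (from 2',4'-dimethoxyacetophenone) with an aryl bromide (from 2,3-dimethoxybenzaldehyde), then chelation-controlled unmasking of the two ortho phenols.
- Ring order: both benzene rings are bought, the biaryl bond is made first, and the two pyranone rings are formed in one operation at the end.

## Route

Step 1
Reactants: 1 1-(2,4-dimethoxyphenyl)ethanone
Product: 2 1-(5-bromo-2,4-dimethoxyphenyl)ethanone
Conditions: NBS (1.05 equiv), MeCN, 0 °C → rt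
Reagents that add atoms: N-bromosuccinimide, O=C1CCC(=O)N1Br
Why: Electrophilic aromatic bromination goes to C5 (para to the 2-OMe, ortho to the 4-OMe, meta to the acetyl) because C3 is flanked by two methoxy groups, and NBS in MeCN without acid or initiator leaves the methyl ketone alone.

Step 2
Reactants: 2 1-(5-bromo-2,4-dimethoxyphenyl)ethanone
Product: 3 1-[2,4-dimethoxy-5-(4,4,5,5-tetramethyl-1,3,2-dioxaborolan-2-yl)phenyl]ethanone
Conditions: B2pin2 (1.2 equiv), PdCl2(dppf) (3 mol %), KOAc (3 equiv), 1,4-dioxane, 90 °C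
Reagents that add atoms: bis(pinacolato)diboron, CC1(C)OB(OC1(C)C)B1OC(C)(C)C(C)(C)O1
Why: Miyaura borylation of an aryl bromide tolerates the ketone and ethers, and the weak base KOAc prevents the boronate from coupling with unreacted bromide.

Step 3
Reactants: 4 2,3-dimethoxybenzaldehyde
Product: 5 6-bromo-2,3-dimethoxybenzaldehyde
Conditions: NBS (1.5 equiv), DMF, rt, 48 h
Reagents that add atoms: N-bromosuccinimide, O=C1CCC(=O)N1Br
Why: Electrophilic aromatic bromination is directed para to the conjugated 3-OMe (C6), since the 2-OMe is twisted out of conjugation between its two neighbours and activates C5 only weakly.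

Step 4
Reactants: 5 6-bromo-2,3-dimethoxybenzaldehyde
Product: 6 rac-1-(6-bromo-2,3-dimethoxyphenyl)ethanol
Conditions: MeMgBr (1.2 equiv), THF, 0 °C; then H2O
Reagents that add atoms: methylmagnesium bromide, C[Mg]Br
Why: Grignard addition to the aldehyde is fast at 0 °C while the aryl bromide does not exchange with MeMgBr; the new carbinol centre is racemic and is erased in the next step.

Step 5
Reactants: 6 rac-1-(6-bromo-2,3-dimethoxyphenyl)ethanol
Product: 7 1-(6-bromo-2,3-dimethoxyphenyl)ethanone
Conditions: Dess–Martin periodinane (1.3 equiv), CH2Cl2, rt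
Reagents that add atoms: none
Why: Dess–Martin oxidation converts the hindered secondary benzylic alcohol to the methyl ketone under neutral conditions that leave the bromide and ethers untouched.

Step 6
Reactants: 3 1-[2,4-dimethoxy-5-(4,4,5,5-tetramethyl-1,3,2-dioxaborolan-2-yl)phenyl]ethanone; 7 1-(6-bromo-2,3-dimethoxyphenyl)ethanone
Product: 8 1-[5-(2-acetyl-3,4-dimethoxyphenyl)-2,4-dimethoxyphenyl]ethanone
Conditions: Pd(OAc)2 (3 mol %), SPhos (6 mol %), K3PO4 (3 equiv), toluene/H2O 10:1, 90 °C
Reagents that add atoms: none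
Why: Suzuki–Miyaura cross-coupling; the ortho acetyl speeds oxidative addition of 7 to zerovalent palladium, SPhos handles the di-ortho-substituted biaryl, and with all phenols masked as methyl ethers nothing else reacts.

Step 7
Reactants: 8 1-[5-(2-acetyl-3,4-dimethoxyphenyl)-2,4-dimethoxyphenyl]ethanone
Product: 9 1-[5-(2-acetyl-3-hydroxy-4-methoxyphenyl)-2-hydroxy-4-methoxyphenyl]ethanone
Conditions: BCl3 (1 M in CH2Cl2, 2.4 equiv), CH2Cl2, −78 → 0 °C; then H2O
Reagents that add atoms: none
Why: Chelation-directed Lewis-acid ether cleavage: BCl3 binds each ketone oxygen and demethylates only the OMe ortho to it through a six-membered chelate, leaving the two non-chelated methoxy groups in place at or below 0 °C with limited reagent.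

Step 8
Reactants: 9 1-[5-(2-acetyl-3-hydroxy-4-methoxyphenyl)-2-hydroxy-4-methoxyphenyl]ethanone; 10 ethyl 3-phenylpropanoate
Product: 11 1-[2-hydroxy-5-[3-hydroxy-4-methoxy-2-(3-oxo-5-phenylpentanoyl)phenyl]-4-methoxyphenyl]-5-phenylpentane-1,3-dione
Conditions: NaH (10 equiv), 10 (4 equiv), THF, 0 °C → reflux; then 1 M HCl, 0 °C
Reagents that add atoms: none
Why: Two-fold intermolecular crossed Claisen condensation: each phenoxide/ketone-enolate dianion attacks the ester carbonyl at its unhindered terminal carbon, and irreversible deprotonation of the β-diketones by excess NaH drives both acylations to completion.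

Step 9
Reactants: 11 1-[2-hydroxy-5-[3-hydroxy-4-methoxy-2-(3-oxo-5-phenylpentanoyl)phenyl]-4-methoxyphenyl]-5-phenylpentane-1,3-dione
Product: 13 7-methoxy-6-[8-methoxy-4-oxo-2-(2-phenylethyl)-4H-chromen-5-yl]-2-(2-phenylethyl)-4H-chromen-4-one, via bis-hemiketal 12 (not isolated)
Conditions: conc. HCl (cat.), AcOH, 100 °C
Reagents that add atoms: none
Why: Acid-catalysed cyclodehydration (chromone ring closure): each ortho phenol adds to the distal ketone to give a six-membered hemiketal that loses water to the conjugated 4-pyranone, and the methyl ethers are stable to HCl/AcOH.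

Step 10
Reactants: 13 7-methoxy-6-[8-methoxy-4-oxo-2-(2-phenylethyl)-4H-chromen-5-yl]-2-(2-phenylethyl)-4H-chromen-4-one
Product: 14 7-hydroxy-6-[8-hydroxy-4-oxo-2-(2-phenylethyl)-4H-chromen-5-yl]-2-(2-phenylethyl)-4H-chromen-4-one
Conditions: BBr3 (1 M in CH2Cl2, 8 equiv), CH2Cl2, −78 °C → rt; then H2O
Reagents that add atoms: none
Why: BBr3 cleavage of aryl methyl ethers (excess reagent compensates for binding to the two pyranone carbonyls); the chromone rings and phenylethyl chains are inert and no stereocentre is involved.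

## Compound list

1 | 1-(2,4-dimethoxyphenyl)ethanone | CC(=O)c1ccc(OC)cc1OC | starting material
2 | 1-(5-bromo-2,4-dimethoxyphenyl)ethanone | CC(=O)c1cc(Br)c(OC)cc1OC | intermediate
3 | 1-[2,4-dimethoxy-5-(4,4,5,5-tetramethyl-1,3,2-dioxaborolan-2-yl)phenyl]ethanone | CC(=O)c1cc(B2OC(C)(C)C(C)(C)O2)c(OC)cc1OC | intermediate
4 | 2,3-dimethoxybenzaldehyde | COc1cccc(C=O)c1OC | starting material
5 | 6-bromo-2,3-dimethoxybenzaldehyde | COc1ccc(Br)c(C=O)c1OC | intermediate
6 | rac-1-(6-bromo-2,3-dimethoxyphenyl)ethanol (racemate) | COc1ccc(Br)c(C(C)O)c1OC | intermediate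
7 | 1-(6-bromo-2,3-dimethoxyphenyl)ethanone | COc1ccc(Br)c(C(C)=O)c1OC | intermediate
8 | 1-[5-(2-acetyl-3,4-dimethoxyphenyl)-2,4-dimethoxyphenyl]ethanone | CC(=O)c1cc(-c2ccc(OC)c(OC)c2C(C)=O)c(OC)cc1OC | intermediate
9 | 1-[5-(2-acetyl-3-hydroxy-4-methoxyphenyl)-2-hydroxy-4-methoxyphenyl]ethanone | CC(=O)c1cc(-c2ccc(OC)c(O)c2C(C)=O)c(OC)cc1O | intermediate
10 | ethyl 3-phenylpropanoate | CCOC(=O)CCc1ccccc1 | starting material
11 | 1-[2-hydroxy-5-[3-hydroxy-4-methoxy-2-(3-oxo-5-phenylpentanoyl)phenyl]-4-methoxyphenyl]-5-phenylpentane-1,3-dione (drawn as the tetraketo tautomer) | O=C(CCc1ccccc1)CC(=O)c1cc(-c2ccc(OC)c(O)c2C(=O)CC(=O)CCc2ccccc2)c(OC)cc1O | intermediate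
12 | 2-hydroxy-6-[2-hydroxy-8-methoxy-4-oxo-2-(2-phenylethyl)chroman-5-yl]-7-methoxy-2-(2-phenylethyl)chroman-4-one (bis-hemiketal, mixture of diastereomers) | O=C1CC(O)(CCc2ccccc2)Oc2cc(OC)c(-c3ccc(OC)c4OC(O)(CCc5ccccc5)CC(=O)c34)cc12 | intermediate
13 | 7-methoxy-6-[8-methoxy-4-oxo-2-(2-phenylethyl)-4H-chromen-5-yl]-2-(2-phenylethyl)-4H-chromen-4-one | O=c1cc(CCc2ccccc2)oc2cc(OC)c(-c3ccc(OC)c4oc(CCc5ccccc5)cc(=O)c34)cc12 | intermediate
14 | 7-hydroxy-6-[8-hydroxy-4-oxo-2-(2-phenylethyl)-4H-chromen-5-yl]-2-(2-phenylethyl)-4H-chromen-4-one (CNP0279305.0) | O=c1cc(CCc2ccccc2)oc2cc(O)c(-c3ccc(O)c4oc(CCc5ccccc5)cc(=O)c34)cc12 | target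

## Summary

Total step count: 10.
Longest linear sequence: 8 steps (4 → 5 → 6 → 7 → 8 → 9 → 11 → 13 → 14; steps 3, 4, 5, 6, 7, 8, 9, 10).

Steps most likely to fail, each with one fallback:

- **Step 8 (two-fold Claisen condensation).** The substrate must be acylated twice as a poorly soluble polyanion, and the ester can self-condense. The fallback sets out from 9 and comes back at 11. Both phenols of 9 are esterified with 3-phenylpropanoyl chloride (pyridine, cat. DMAP, CH2Cl2) to give 2-acetyl-4-[2-acetyl-4-methoxy-3-(3-phenylpropanoyloxy)phenyl]-5-methoxyphenyl 3-phenylpropanoate F1. A Baker–Venkataraman O-to-C acyl migration (KOH, pyridine, 50 °C) then delivers both β-diketone arms and gives 11.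

- **Step 7 (selective double demethylation).** The ring B methoxy group next to the newly formed aryloxyboron chloride may also be cleaved, or the hindered ring B ketone may react slowly. The fallback sets out from 8 and comes back at 14. Compound 8 is condensed directly with 10 (NaH, THF, reflux) to give 1-[5-[3,4-dimethoxy-2-(3-oxo-5-phenylpentanoyl)phenyl]-2,4-dimethoxyphenyl]-5-phenylpentane-1,3-dione F2. Heating F2 in 48% HBr/AcOH cleaves all four methyl ethers and closes both pyranone rings in the same pot, so no selectivity between the ethers is needed and 14 is reached directly.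

- **Step 6 (Suzuki–Miyaura coupling).** The electron-rich boronate 3 may protodeboronate before it couples at the position next to the acetyl group of 7. The fallback sets out from 7 (partner 2) and comes back at 8, with the roles of the two rings exchanged. Miyaura borylation of 7 (B2pin2, PdCl2(dppf), KOAc, dioxane, 90 °C) gives 1-[2,3-dimethoxy-6-(4,4,5,5-tetramethyl-1,3,2-dioxaborolan-2-yl)phenyl]ethanone F3. F3 is then coupled with bromide 2 (Pd(OAc)2, SPhos, K3PO4, toluene/H2O, 90 °C) to give 8.

## Further compounds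

F1 | step 8 | 2-acetyl-4-[2-acetyl-4-methoxy-3-(3-phenylpropanoyloxy)phenyl]-5-methoxyphenyl 3-phenylpropanoate | CC(=O)c1cc(-c2ccc(OC)c(OC(=O)CCc3ccccc3)c2C(C)=O)c(OC)cc1OC(=O)CCc1ccccc1
F2 | step 7 | 1-[5-[3,4-dimethoxy-2-(3-oxo-5-phenylpentanoyl)phenyl]-2,4-dimethoxyphenyl]-5-phenylpentane-1,3-dione | O=C(CCc1ccccc1)CC(=O)c1cc(-c2ccc(OC)c(OC)c2C(=O)CC(=O)CCc2ccccc2)c(OC)cc1OC
F3 | step 6 | 1-[2,3-dimethoxy-6-(4,4,5,5-tetramethyl-1,3,2-dioxaborolan-2-yl)phenyl]ethanone | COc1ccc(B2OC(C)(C)C(C)(C)O2)c(C(C)=O)c1OC
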